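**Plan**

1. Numbering and α/β as used for the gibberellins (ring A: C1–C5, C10; ring B: C5, C6, C8, C9, C10; ring C: C8, C9, C11–C14; ring D: C8, C14, C13, C16, C15; β is the face of H-5 and H-9; "exo" at C16 is the side of the one-carbon bridge C14). Retrosynthesis: C16 carbinol → 16-ketone → 16-methylidene; ring D is opened at C13–C16 with a helper ketone at C14; ring B is then cut at C9–C10 and C6–C8 together, which separates a ring A keto ester (10) from 2-propargylcyclohexenone (16).
2. Enabling feature: ring B is a cyclopentane whose C10–C5–C6 edge is a β,γ-unsaturated carbonyl unit on ring A and whose C8–C9 edge is the α,β-bond of a ring C enone. A tertiary C10 radical can therefore add to C9 and the C8 enolate can close on C6, a three-plus-two union at the two quaternary carbons C10 and C8.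
3. Forward order: ring A (oxidative radical cyclization of a β-keto ester), ring C (bought as cyclohexane-1,3-dione), ring B (key step), ring D (gold-catalysed 5-exo-dig closure), then removal of the helpers (C14 ketone, C6 hydroxyl, benzyl groups) and methyl addition at C16.
4. Stereochemistry: C4/C5 relative configuration from the chair transition state of the radical cyclization; absolute configuration and C3 from a Corey–Bakshi–Shibata reduction of the racemic ketone with separation of the two diastereomers; C10, C9 and C8 from substrate control in the key step; C13 from the bridging geometry; C6 by equilibration; C16 from exo attack of the methyl nucleophile.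

Key step: step 12

**Route**

Step 1
Reactants: 1 methyl 4-methylpent-3-enoate
Product: 2 methyl (E)-5-hydroxy-4-methylpent-3-enoate
Conditions: SeO2 (0.3 equiv), t-BuOOH, CH2Cl2, rt
Reagents that add atoms: tert-butyl hydroperoxide, CC(C)(C)OO
Why: Riley allylic oxidation (ene reaction, then 2,3-sigmatropic shift) of a trisubstituted alkene should take the (E)-methyl group of the more substituted alkene carbon and give the E allylic alcohol.

Step 2
Reactants: 2 methyl (E)-5-hydroxy-4-methylpent-3-enoate
Product: 3 methyl (E)-5-bromo-4-methylpent-3-enoate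
Conditions: CBr4, PPh3, CH2Cl2, 0 °C
Reagents that add atoms: carbon tetrabromide, BrC(Br)(Br)Br
Why: Appel reaction; the primary allylic alcohol should be displaced by bromide at the oxyphosphonium stage without change of alkene geometry.

Step 3
Reactants: 4 benzyl 2-methyl-3-oxobutanoate; 3 methyl (E)-5-bromo-4-methylpent-3-enoate
Product: 5 9-benzyl 1-methyl (E)-4,8-dimethyl-7-oxonon-3-enedioate
Conditions: LDA (2.1 equiv), THF, −78 to 0 °C; then 3, −78 to 0 °C
Reagents that add atoms: none
Why: Acetoacetate dianion alkylation; the terminal carbanion is the more reactive site and should displace the allylic bromide by SN2 faster than it deprotonates the ester.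

Step 4
Reactants: 5 9-benzyl 1-methyl (E)-4,8-dimethyl-7-oxonon-3-enedioate
Product: 6 rac-benzyl (1S,2S)-2-(2-methoxy-2-oxoethyl)-1-methyl-3-methylidene-6-oxocyclohexane-1-carboxylate (racemate; the enantiomer carried forward is drawn)
Conditions: Mn(OAc)3·2H2O (2.2 equiv), Cu(OAc)2·H2O (1 equiv), AcOH, rt
Reagents that add atoms: none
Why: Oxidative free-radical cyclization: the trivalent manganese enolate should give the α-keto ester radical at C4, which closes 6-endo-trig on the trisubstituted alkene through a chair with the alkene substituent equatorial (ester cis to the C5 side chain), and Cu(OAc)2 should oxidize the tertiary C10 radical to the exocyclic alkene (a minor ring-alkene isomer would give the same C10 radical in step 12).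

Step 5
Reactants: 6 rac-benzyl (1S,2S)-2-(2-methoxy-2-oxoethyl)-1-methyl-3-methylidene-6-oxocyclohexane-1-carboxylate
Product: 7 benzyl (1S,2S,6S)-6-hydroxy-2-(2-methoxy-2-oxoethyl)-1-methyl-3-methylidenecyclohexane-1-carboxylate
Conditions: (R)-2-methyl-CBS-oxazaborolidine (0.2 equiv), catecholborane, PhMe, −78 °C; chromatographic separation of the two diastereomeric alcohols
Reagents that add atoms: none
Why: Corey–Bakshi–Shibata reduction; the catalyst should deliver hydride to the same ketone face in both enantiomers (quaternary C4 as the large group, giving the S carbinol), so the racemate becomes two separable diastereomers, and the one with hydroxyl cis to the C4 methyl group is 7 as a single enantiomer; catecholborane is used because it does not hydroborate the alkene.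

Step 6
Reactants: 7 benzyl (1S,2S,6S)-6-hydroxy-2-(2-methoxy-2-oxoethyl)-1-methyl-3-methylidenecyclohexane-1-carboxylate
Product: 8 benzyl (1S,2S,6S)-6-(benzyloxy)-2-(2-methoxy-2-oxoethyl)-1-methyl-3-methylidenecyclohexane-1-carboxylate
Conditions: 2-benzyloxy-1-methylpyridinium triflate, MgO, PhCF3, 85 °C
Reagents that add atoms: 2-benzyloxy-1-methylpyridinium trifluoromethanesulfonate, C[n+]1ccccc1OCc1ccccc1.[O-]S(=O)(=O)C(F)(F)F
Why: Neutral benzyl transfer from the pyridinium salt should etherify the hindered alcohol without base (retro-aldol of the β-hydroxy ester) or strong acid (alkene migration).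

Step 7
Reactants: 8 benzyl (1S,2S,6S)-6-(benzyloxy)-2-(2-methoxy-2-oxoethyl)-1-methyl-3-methylidenecyclohexane-1-carboxylate
Product: 9 benzyl (1S,2S,6S)-6-(benzyloxy)-2-(1-hydroxy-2-methoxy-2-oxoethyl)-1-methyl-3-methylidenecyclohexane-1-carboxylate (both carbinol epimers)
Conditions: KHMDS, THF, −78 °C; then 3-phenyl-2-(phenylsulfonyl)oxaziridine, −78 °C
Reagents that add atoms: 3-phenyl-2-(phenylsulfonyl)-1,2-oxaziridine, O=S(=O)(c1ccccc1)N1OC1c1ccccc1
Why: Enolate hydroxylation; only the methyl ester has α-hydrogens (the benzyl ester sits on a quaternary carbon), so the enolate should form at C6 alone and take oxygen from the oxaziridine.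

Step 8
Reactants: 9 benzyl (1S,2S,6S)-6-(benzyloxy)-2-(1-hydroxy-2-methoxy-2-oxoethyl)-1-methyl-3-methylidenecyclohexane-1-carboxylate
Product: 10 benzyl (1S,2S,6S)-6-(benzyloxy)-2-(2-methoxy-2-oxoacetyl)-1-methyl-3-methylidenecyclohexane-1-carboxylate
Conditions: DMP, NaHCO3, CH2Cl2, 0 °C; used without storage
Reagents that add atoms: none
Why: Dess–Martin oxidation under buffered, non-enolizing conditions should give the α-keto ester without epimerization at C5 or migration of the alkene into conjugation.

Step 9
Reactants: 11 cyclohexane-1,3-dione; 12 3-bromoprop-1-yne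
Product: 13 2-(prop-2-yn-1-yl)cyclohexane-1,3-dione
Conditions: KOH, H2O, rt to 50 °C
Reagents that add atoms: none
Why: C-alkylation of the dione enolate in water, where hydrogen bonding to oxygen favours carbon attack on the propargylic bromide.

Step 10
Reactants: 13 2-(prop-2-yn-1-yl)cyclohexane-1,3-dione
Product: 14 3-(2-methylpropoxy)-2-(prop-2-yn-1-yl)cyclohex-2-en-1-one
Conditions: i-BuOH, TsOH (cat.), PhMe, reflux, Dean–Stark trap
Reagents that add atoms: 2-methylpropan-1-ol, CC(C)CO
Why: Acid-catalysed vinylogous ester formation driven by removal of water.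

Step 11
Reactants: 14 3-(2-methylpropoxy)-2-(prop-2-yn-1-yl)cyclohex-2-en-1-one
Product: 16 2-(prop-2-yn-1-yl)cyclohex-2-en-1-one, via 3-(2-methylpropoxy)-2-(prop-2-yn-1-yl)cyclohex-2-en-1-ol 15 (not isolated)
Conditions: LiAlH4, Et2O, 0 °C; then 2 M HCl, rt
Reagents that add atoms: none
Why: Stork–Danheiser transposition; 1,2-reduction of the vinylogous ester and acid hydrolysis of the enol ether with loss of water should give the 2-substituted enone.

Step 12
Reactants: 10 benzyl (1S,2S,6S)-6-(benzyloxy)-2-(2-methoxy-2-oxoacetyl)-1-methyl-3-methylidenecyclohexane-1-carboxylate; 16 2-(prop-2-yn-1-yl)cyclohex-2-en-1-one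
Product: 18 tricyclic aldol adduct (19-benzyl 7-methyl 3β-benzyloxy-6-hydroxy-14-oxo-13,16-secogibberell-16-yne-7,19-dioate; C6 configuration open), via iron enolate of the Giese adduct 17 (not isolated)
Conditions: Fe(acac)3 (0.5 equiv), PhSiH3 (2.5 equiv), 16 (3 equiv), EtOH/ethylene glycol (5:1), 35 °C
Reagents that add atoms: none
Why: Proposed new method: the iron hydride formed from Fe(acac)3 and PhSiH3 should transfer a hydrogen atom to the C20 methylidene carbon of 10 (Markovnikov), the tertiary C10 radical should add to the unsubstituted β-carbon C9 of enone 16 (Giese addition, C9–C10 bond), divalent iron should reduce the resulting α-keto radical to the C8 enolate 17, and this enolate should add to the C6 ketone of the keto ester (aldol addition, C6–C8 bond) before ethanol protonates it. The closest known reaction type is the radical–polar crossover annulation in which hydrogen atom transfer to an alkenyl aldehyde, Giese addition to an enone and aldol closure build a six-membered ring; a five-membered ring from a β,γ-unsaturated α-keto ester and a 2-substituted cyclohexenone has not been shown. Ring B closes in the 5-(enolexo)-exo-trig mode, the enolate double bond C8=C14 lying outside the new ring. C10 is controlled by ring A: the axial C4 benzyl ester (1,3 to C10) screens the α face and the bond forms on the β face, trans to the C5 side chain, which gives the trans A/B fusion with the C20 methyl α. C9 is set by the face of the enone that meets the radical (H-9 should point over ring A, the flat carbonyl-bearing C8 flank should lie next to the C5 keto ester, where one iron centre can bind both carbonyl groups, and the C11 methylene should take the open sector beside C1), C8 follows from C9 because the three-atom tether can reach only the enolate face that gives a cis B/C fusion with the propargyl group anti to C10, and C6 is not controlled and is erased in step 17. The step needs hydrogen atom transfer to the 1,1-disubstituted alkene only (the enone, the alkyne and the carbonyl groups are poor acceptors of the hydrogen atom), ring closure faster than enolate protonation (secured by the strongly electrophilic ketone held in a five-ring relationship) and the enone face selectivity just named, which rests on steric and chelation bias alone.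

Step 13
Reactants: 18 tricyclic aldol adduct
Product: 19 6-O-TBS ether 14-TBS enol ether of 18 (13-ene)
Conditions: TBSOTf (3.5 equiv), Et3N, CH2Cl2, 0 °C to rt
Reagents that add atoms: tert-butyldimethylsilyl trifluoromethanesulfonate, CC(C)(C)[Si](C)(C)OS(=O)(=O)C(F)(F)F
Why: Soft enolization with silyl triflate and amine; C13 is the only enolizable position of the C14 ketone (C8 is quaternary), and silylation of the tertiary hydroxyl blocks retro-aldol cleavage of the C6–C8 bond.

Step 14
Reactants: 19 bis-silyl compound
Product: 20 19-benzyl 7-methyl 3β-benzyloxy-6-(tert-butyldimethylsilyloxy)-14-oxogibberell-16-ene-7,19-dioate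
Conditions: Ph3PAuCl (5 mol %), AgBF4 (5 mol %), CH2Cl2/MeOH (10:1), rt
Reagents that add atoms: none
Why: Conia-ene-type carbocyclization; the silyl enol ether carbon C13 should attack the alkyne activated by monovalent gold in the 5-exo-dig mode to close ring D with the 16-methylidene group, and C13 can only be formed with the bridge on the face that carries the propargyl arm.

Step 15
Reactants: 20 tetracyclic C14 ketone
Product: 21 14-(4-methylbenzenesulfonyl)hydrazone of 20
Conditions: TsNHNH2, AcOH (cat.), EtOH, 75 °C
Reagents that add atoms: 4-methylbenzenesulfonohydrazide, Cc1ccc(S(=O)(=O)NN)cc1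
Why: Hydrazone condensation; the one-carbon-bridge ketone is angle-strained and should condense despite its hindered flanks, and the non-basic conditions spare the esters and the β-silyloxy ketone.

Step 16
Reactants: 21 C14 tosylhydrazone
Product: 23 19-benzyl 7-methyl 3β-benzyloxy-6-(tert-butyldimethylsilyloxy)gibberell-16-ene-7,19-dioate, via N-boryl alkylhydrazine 22 (not isolated)
Conditions: catecholborane, CHCl3, 0 °C to rt; then NaOAc·3H2O, reflux
Reagents that add atoms: none
Why: Caglioti-type reduction; hydride addition to the C=N bond, acetate-induced loss of sulfinate and loss of N2 from the diazene should leave the C14 methylene without base strong enough to touch the esters, and uncatalysed catecholborane does not hydroborate the alkene at this temperature.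

Step 17
Reactants: 23 C14-methylene silyloxy ester
Product: 25 19-benzyl 7-methyl 3β-benzyloxygibberell-16-ene-7,19-dioate (H-6α), via samarium ester enolate 24 (not isolated)
Conditions: SmI2 (5 equiv), HMPA, THF, MeOH, 0 °C to rt; then t-BuOK (0.3 equiv), t-BuOH, 40 °C
Reagents that add atoms: none
Why: Reductive cleavage of an α-oxygenated ester by divalent samarium (two single-electron transfers, loss of silanolate) should give enolate 24, which methanol protonates, and the alkoxide equilibration should settle C6 in the more stable configuration with the C7 ester trans to C4 on ring B.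

Step 18
Reactants: 25 16-methylidene diester
Product: 27 19-benzyl 7-methyl 3β-benzyloxy-16-oxo-17-norgibberellane-7,19-dioate, via 16,17-diol 26 (not isolated)
Conditions: OsO4 (2 mol %), NaIO4, 2,6-lutidine, dioxane/H2O (3:1), rt
Reagents that add atoms: osmium tetroxide (catalytic), O=[Os](=O)(=O)=O; sodium periodate (terminal oxidant), [Na+].[O-][I](=O)(=O)=O
Why: Lemieux–Johnson oxidation; dihydroxylation of the only alkene and periodate cleavage should give the 16-ketone while leaving the benzyl groups untouched.

Step 19
Reactants: 27 16-ketone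
Product: 28 19-benzyl 7-methyl 3β-benzyloxy-16-hydroxygibberellane-7,19-dioate (16-hydroxyl endo and 16-methyl exo)
Conditions: MeMgBr, CeCl3, THF, −78 °C
Reagents that add atoms: methylmagnesium bromide, C[Mg]Br
Why: Grignard addition as the organocerium reagent; the methyl group should enter from the exo face (side of the C14 bridge) because the axial hydrogen on C11 of the three-carbon bridge screens the endo face, which places the hydroxyl endo as in the target, and at −78 °C the two hindered esters should not react.

Step 20
Reactants: 28 16-methyl carbinol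
Product: 29 3β,16-dihydroxy-7-methoxy-7-oxogibberellan-19-oic acid
Conditions: H2 (1 atm), Pd/C (10 %), EtOAc/MeOH, rt
Reagents that add atoms: none
Why: Hydrogenolysis should remove the benzyl ether and the benzyl ester in one operation; no alkene is left to reduce.

Step 21
Reactants: 29 hydroxy acid methyl ester
Product: 30 3β,7,16-trihydroxygibberellan-19-oic acid (target)
Conditions: LiBH4 (excess), THF, 50 °C; then 1 M HCl, 0 °C
Reagents that add atoms: none
Why: Borohydride reduction; the C19 acid is converted in the flask to its lithium carboxylate, which LiBH4 does not reduce, so only the C7 methyl ester should be taken to the primary alcohol.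

**Compound list**

1 | methyl 4-methylpent-3-enoate | COC(=O)CC=C(C)C | starting material
2 | methyl (E)-5-hydroxy-4-methylpent-3-enoate | COC(=O)C/C=C(\C)CO | intermediate
3 | methyl (E)-5-bromo-4-methylpent-3-enoate | COC(=O)C/C=C(\C)CBr | intermediate
4 | benzyl 2-methyl-3-oxobutanoate | CC(=O)C(C)C(=O)OCc1ccccc1 | starting material
5 | 9-benzyl 1-methyl (E)-4,8-dimethyl-7-oxonon-3-enedioate | COC(=O)C/C=C(\C)CCC(=O)C(C)C(=O)OCc1ccccc1 | intermediate
6 | rac-benzyl (1S,2S)-2-(2-methoxy-2-oxoethyl)-1-methyl-3-methylidene-6-oxocyclohexane-1-carboxylate (racemate; enantiomer carried forward drawn) | C=C1CCC(=O)[C@@](C)(C(=O)OCc2ccccc2)[C@H]1CC(=O)OC | intermediate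
7 | benzyl (1S,2S,6S)-6-hydroxy-2-(2-methoxy-2-oxoethyl)-1-methyl-3-methylidenecyclohexane-1-carboxylate | C=C1CC[C@H](O)[C@@](C)(C(=O)OCc2ccccc2)[C@H]1CC(=O)OC | intermediate
8 | benzyl (1S,2S,6S)-6-(benzyloxy)-2-(2-methoxy-2-oxoethyl)-1-methyl-3-methylidenecyclohexane-1-carboxylate | C=C1CC[C@H](OCc2ccccc2)[C@@](C)(C(=O)OCc2ccccc2)[C@H]1CC(=O)OC | intermediate
9 | benzyl (1S,2S,6S)-6-(benzyloxy)-2-(1-hydroxy-2-methoxy-2-oxoethyl)-1-methyl-3-methylidenecyclohexane-1-carboxylate (carbinol epimers) | C=C1CC[C@H](OCc2ccccc2)[C@@](C)(C(=O)OCc2ccccc2)[C@H]1C(O)C(=O)OC | intermediate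
10 | benzyl (1S,2S,6S)-6-(benzyloxy)-2-(2-methoxy-2-oxoacetyl)-1-methyl-3-methylidenecyclohexane-1-carboxylate (ring A fragment) | C=C1CC[C@H](OCc2ccccc2)[C@@](C)(C(=O)OCc2ccccc2)[C@H]1C(=O)C(=O)OC | intermediate
11 | cyclohexane-1,3-dione | O=C1CCCC(=O)C1 | starting material
12 | 3-bromoprop-1-yne | C#CCBr | starting material
13 | 2-(prop-2-yn-1-yl)cyclohexane-1,3-dione | O=C1CCCC(=O)C1CC#C | intermediate
14 | 3-(2-methylpropoxy)-2-(prop-2-yn-1-yl)cyclohex-2-en-1-one | CC(C)COC1=C(CC#C)C(=O)CCC1 | intermediate
15 | 3-(2-methylpropoxy)-2-(prop-2-yn-1-yl)cyclohex-2-en-1-ol (not isolated) | CC(C)COC1=C(CC#C)C(O)CCC1 | intermediate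
16 | 2-(prop-2-yn-1-yl)cyclohex-2-en-1-one (ring C fragment) | O=C1CCCC=C1CC#C | intermediate
17 | iron enolate of the Giese adduct, C9–C10 bond formed, ring B open, drawn as the enolate anion (not isolated) | C[C@@]1([C@@H]2CCCC([O-])=C2CC#C)CC[C@H](OCc2ccccc2)[C@@](C)(C(=O)OCc2ccccc2)[C@H]1C(=O)C(=O)OC | intermediate
18 | 19-benzyl 7-methyl 3β-benzyloxy-6-hydroxy-14-oxo-13,16-secogibberell-16-yne-7,19-dioate (rings A/B/C; A/B trans, B/C cis; C6 configuration open) | C[C@@]12CC[C@H](OCc3ccccc3)[C@@](C)(C(=O)OCc3ccccc3)[C@H]1C(O)(C(=O)OC)[C@@]3(CC#C)C(=O)CCC[C@@H]23 | intermediate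
19 | 6-O-TBS ether 14-TBS enol ether of 18 (13-ene) | C[C@@]12CC[C@H](OCc3ccccc3)[C@@](C)(C(=O)OCc3ccccc3)[C@H]1C(O[Si](C)(C)C(C)(C)C)(C(=O)OC)[C@@]3(CC#C)C(O[Si](C)(C)C(C)(C)C)=CCC[C@@H]23 | intermediate
20 | 19-benzyl 7-methyl 3β-benzyloxy-6-(tert-butyldimethylsilyloxy)-14-oxogibberell-16-ene-7,19-dioate | C[C@@]12CC[C@H](OCc4ccccc4)[C@@](C)(C(=O)OCc4ccccc4)[C@H]1C(O[Si](C)(C)C(C)(C)C)(C(=O)OC)[C@@]13C(=O)[C@@H](CC[C@@H]21)C(=C)C3 | intermediate
21 | 14-(4-methylbenzenesulfonyl)hydrazone of 20 | C[C@@]12CC[C@H](OCc4ccccc4)[C@@](C)(C(=O)OCc4ccccc4)[C@H]1C(O[Si](C)(C)C(C)(C)C)(C(=O)OC)[C@@]13C(=NNS(=O)(=O)c5ccc(C)cc5)[C@@H](CC[C@@H]21)C(=C)C3 | intermediate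
22 | 14-[N-(1,3,2-benzodioxaborol-2-yl)-N'-tosylhydrazino] compound (not isolated) | C[C@@]12CC[C@H](OCc4ccccc4)[C@@](C)(C(=O)OCc4ccccc4)[C@H]1C(O[Si](C)(C)C(C)(C)C)(C(=O)OC)[C@@]13C(N(NS(=O)(=O)c5ccc(C)cc5)B5Oc6ccccc6O5)[C@@H](CC[C@@H]21)C(=C)C3 | intermediate
23 | 19-benzyl 7-methyl 3β-benzyloxy-6-(tert-butyldimethylsilyloxy)gibberell-16-ene-7,19-dioate | C[C@@]12CC[C@H](OCc4ccccc4)[C@@](C)(C(=O)OCc4ccccc4)[C@H]1C(O[Si](C)(C)C(C)(C)C)(C(=O)OC)[C@@]13C[C@@H](CC[C@@H]21)C(=C)C3 | intermediate
24 | samarium ester enolate at C6=C7, drawn as the enolate anion (not isolated) | C[C@@]12CC[C@H](OCc4ccccc4)[C@@](C)(C(=O)OCc4ccccc4)[C@H]1C(=C([O-])OC)[C@@]13C[C@@H](CC[C@@H]21)C(=C)C3 | intermediate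
25 | 19-benzyl 7-methyl 3β-benzyloxygibberell-16-ene-7,19-dioate (H-6α) | C[C@@]12CC[C@H](OCc4ccccc4)[C@@](C)(C(=O)OCc4ccccc4)[C@H]1[C@H](C(=O)OC)[C@@]13C[C@@H](CC[C@@H]21)C(=C)C3 | intermediate
26 | 16,17-diol of 25, 16-hydroxyl exo (not isolated) | C[C@@]12CC[C@H](OCc4ccccc4)[C@@](C)(C(=O)OCc4ccccc4)[C@H]1[C@H](C(=O)OC)[C@@]13C[C@@H](CC[C@@H]21)[C@](CO)(O)C3 | intermediate
27 | 19-benzyl 7-methyl 3β-benzyloxy-16-oxo-17-norgibberellane-7,19-dioate | C[C@@]12CC[C@H](OCc4ccccc4)[C@@](C)(C(=O)OCc4ccccc4)[C@H]1[C@H](C(=O)OC)[C@@]13C[C@@H](CC[C@@H]21)C(=O)C3 | intermediate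
28 | 19-benzyl 7-methyl 3β-benzyloxy-16-hydroxygibberellane-7,19-dioate (16-OH endo, 16-methyl exo) | C[C@@]12CC[C@H](OCc4ccccc4)[C@@](C)(C(=O)OCc4ccccc4)[C@H]1[C@H](C(=O)OC)[C@@]13C[C@@H](CC[C@@H]21)[C@@](C)(O)C3 | intermediate
29 | 3β,16-dihydroxy-7-methoxy-7-oxogibberellan-19-oic acid | C[C@@]12CC[C@H](O)[C@@](C)(C(=O)O)[C@H]1[C@H](C(=O)OC)[C@@]13C[C@@H](CC[C@@H]21)[C@@](C)(O)C3 | intermediate
30 | 3β,7,16-trihydroxygibberellan-19-oic acid (16-OH endo) | C[C@@]12CC[C@H](O)[C@@](C)(C(=O)O)[C@H]1[C@H](CO)[C@@]13C[C@@H](CC[C@@H]21)[C@@](C)(O)C3 | target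

**Count and risks**

Total step count: 21. Longest linear sequence: 18 steps (steps 1–8 and 12–21); steps 9–11 form the side branch.

Most likely to fail:

Step 12 (proposed new method). The enolate may be protonated by the alcohol solvent before ring B closes, the hindered tertiary radical may be reduced instead of adding to the 2-substituted enone, and the selection of the enone face may be poor. Fallback with known chemistry, setting out from 10 and 16: the two fragments are joined by the established iron-hydride reductive olefin–enone coupling (Fe(acac)3, PhSiH3, EtOH, 60 °C) and worked up to the protonated Giese adduct, ketone F1. In a separate operation the more substituted enolate at C8 is generated under equilibrating conditions (t-BuOK, catalytic, in t-BuOH/THF at 0 °C) and closes ring B by intramolecular aldol addition to the keto ester. The sequence comes back to the route at 18. This fallback does not improve the enone face selectivity.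

Step 15. Condensation at the C14 ketone, which is flanked by the quaternary C8 and the bridgehead C13, may stay incomplete, and hydride delivery to the hydrazone in step 16 may then be slow. Fallback, setting out from 20: the ketone is reduced with NaBH4 (MeOH, 0 °C) to the C14 alcohol F2, which is converted with NaH, CS2 and MeI into the S-methyl xanthate F3. Barton–McCombie deoxygenation (Bu3SnH, AIBN, PhMe, 110 °C) then removes the oxygen; the secondary C14 radical has no favourable rearrangement path onto the 16-methylidene group. The sequence comes back to the route at 23.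

Step 17. Electron transfer to the ester next to the quaternary C8 and loss of the silanolate may be slow, so that reduction stalls or the benzyl ester is attacked first. Fallback, setting out from 23: the silyl ether is cleaved with HF·pyridine to the tertiary α-hydroxy ester F4, which is acylated with methyl chlorooxoacetate (DMAP, pyridine) to the mixed oxalate F5. Tin hydride deoxygenation of this tertiary oxalate (Bu3SnH, AIBN, PhMe, 110 °C) goes through the ester-stabilized C6 radical, and the resulting C6 epimers are equilibrated with t-BuOK in t-BuOH as in step 17. The sequence comes back to the route at 25.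

Further compounds
F1 | step 12 | protonated Giese adduct: benzyl (1S,2S,6S)-6-(benzyloxy)-2-(2-methoxy-2-oxoacetyl)-1,3-dimethyl-3-[2-oxo-3-(prop-2-yn-1-yl)cyclohexyl]cyclohexane-1-carboxylate (C8 epimers) | C[C@@]1([C@@H]2CCCC(=O)C2CC#C)CC[C@H](OCc2ccccc2)[C@@](C)(C(=O)OCc2ccccc2)[C@H]1C(=O)C(=O)OC
F2 | step 15 | 14-hydroxy compound from 20 (19-benzyl 7-methyl 3β-benzyloxy-6-(tert-butyldimethylsilyloxy)-14-hydroxygibberell-16-ene-7,19-dioate) | C[C@@]12CC[C@H](OCc4ccccc4)[C@@](C)(C(=O)OCc4ccccc4)[C@H]1C(O[Si](C)(C)C(C)(C)C)(C(=O)OC)[C@@]13C(O)[C@@H](CC[C@@H]21)C(=C)C3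
F3 | step 15 | 14-O-[(methylsulfanyl)carbonothioyl] derivative of F2 (S-methyl xanthate) | C[C@@]12CC[C@H](OCc4ccccc4)[C@@](C)(C(=O)OCc4ccccc4)[C@H]1C(O[Si](C)(C)C(C)(C)C)(C(=O)OC)[C@@]13C(OC(=S)SC)[C@@H](CC[C@@H]21)C(=C)C3
F4 | step 17 | 19-benzyl 7-methyl 3β-benzyloxy-6-hydroxygibberell-16-ene-7,19-dioate | C[C@@]12CC[C@H](OCc4ccccc4)[C@@](C)(C(=O)OCc4ccccc4)[C@H]1C(O)(C(=O)OC)[C@@]13C[C@@H](CC[C@@H]21)C(=C)C3
F5 | step 17 | 6-O-(2-methoxy-2-oxoacetyl) derivative of F4 (mixed methyl oxalate) | C[C@@]12CC[C@H](OCc4ccccc4)[C@@](C)(C(=O)OCc4ccccc4)[C@H]1C(OC(=O)C(=O)OC)(C(=O)OC)[C@@]13C[C@@H](CC[C@@H]21)C(=C)C3
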